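## Retrosynthetic overview

1. The target comes from its tri-O-methyl, bis(dithiane)-masked form; the benzylic centre C9′ is set by SN1 methallylation of an aryl carbinol under A(1,3) control from C1/C10, followed by alkene reduction.
2. The carbinol is the union of two fragments: an aryllithium from a phloroglucinol-derived bromo bis(dithiane) and a decalin aldehyde (C1–CHO).
3. The decalin aldehyde comes from a trans-fused keto ester (C4 ketone and C7 ester, both turned into carbinols by MeMgBr); ring B closes by intramolecular Michael addition of the C5 enolate onto an α-substituted acrylate.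
4. The acrylate comes from a B-alkyl Suzuki coupling of a vinyl ketone with methyl 2-bromoacrylate; quaternary C10 comes from anti-selective vinyl–copper addition to a 3-methyl-4-substituted cyclohexenone.
5. That enone (ring A) comes from an organocatalytic Michael addition / intramolecular aldol condensation of 3-(benzyloxy)propanal with methyl vinyl ketone, which sets C1. Rings form in the order A (aldol), then B (Michael).

Assumption: atom labels follow a eudesmane-type numbering of the target (C1 carries the benzylic carbon C9′, C4 the ring carbinol, C7 the hydroxypropyl group, C10 the angular methyl; ring A = C1–C5/C10, ring B = C5–C10), and compounds 1, 4, 5, 18 and 23 are bought.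

## Route

Step 1
Reactants: 1 methyl acrylate
Product: 2 methyl 2,3-dibromopropanoate (racemic)
Conditions: Br2, CH2Cl2, 0 °C → rt
Reagents that add atoms: bromine, BrBr
Why: Electrophilic anti-addition of bromine to the alkene gives the vicinal dibromide, whose stereocentre is erased in the next step.

Step 2
Reactants: 2 methyl 2,3-dibromopropanoate
Product: 3 methyl 2-bromoprop-2-enoate
Conditions: Et3N, Et2O, 0 °C → rt
Reagents that add atoms: none
Why: E1cB-type dehydrobromination (loss of the acidic α-hydrogen and the β-bromide) delivers the α-bromoacrylate.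

Step 3
Reactants: 4 3-(benzyloxy)propanal; 5 but-3-en-2-one (methyl vinyl ketone)
Product: 7 (S)-4-[(benzyloxy)methyl]cyclohex-2-en-1-one, via keto aldehyde 6 (not isolated)
Conditions: (R)-α,α-diphenylprolinol trimethylsilyl ether (10 mol %), ethyl 3,4-dihydroxybenzoate (20 mol %), neat, 4 °C; then LiOH (0.2 equiv), i-PrOH, rt
Reagents that add atoms: none
Why: Enamine-catalysed Michael addition to the enone (the diarylprolinol ether shields one enamine face and so sets C1) followed by intramolecular aldol condensation closes ring A, i.e. an organocatalytic Robinson annulation.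

Step 4
Reactants: 7 (S)-4-[(benzyloxy)methyl]cyclohex-2-en-1-one
Product: 9 (S)-4-[(benzyloxy)methyl]-3-methylcyclohex-2-en-1-one, via lithium enolate 8 (not isolated)
Conditions: Me2CuLi (from MeLi and CuI), Et2O, −78 → −40 °C; then PhS(Cl)=N-t-Bu, THF, −78 °C → rt
Reagents that add atoms: lithium dimethylcuprate, [Li+].C[Cu-]C
Why: Gilman conjugate addition places the methyl group on C10 (anti to the C1 side chain) and Mukaiyama dehydrogenation of the enolate with N-tert-butylbenzenesulfinimidoyl chloride restores the enone, leaving C1 untouched.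

Step 5
Reactants: 9 (S)-4-[(benzyloxy)methyl]-3-methylcyclohex-2-en-1-one
Product: 11 (3R,4S)-4-[(benzyloxy)methyl]-3-ethenyl-3-methylcyclohexan-1-one, via silyl enol ether 10 (not isolated)
Conditions: CH2=CHMgBr, CuBr·SMe2 (20 mol %), TMSCl, HMPA, THF, −78 → −40 °C; then 1 M HCl
Reagents that add atoms: vinylmagnesium bromide, C=C[Mg]Br
Why: Copper-catalysed, TMSCl-accelerated 1,4-addition to the β,β-disubstituted enone creates quaternary C10; A(1,2) strain with the C10 methyl holds the C1 side chain pseudoaxial, so vinyl enters anti to it and CH3-10 ends up cis to the side chain.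

Step 6
Reactants: 11 (3R,4S)-4-[(benzyloxy)methyl]-3-ethenyl-3-methylcyclohexan-1-one; 3 methyl 2-bromoprop-2-enoate
Product: 13 methyl 4-[(1S,2S)-2-[(benzyloxy)methyl]-1-methyl-5-oxocyclohexyl]-2-methylidenebutanoate, via alkylborane 12 (not isolated)
Conditions: 9-BBN-H, THF, rt; then 3, PdCl2(dppf) (5 mol %), AsPh3, Cs2CO3, DMF/H2O, rt
Reagents that add atoms: none
Why: Anti-Markovnikov hydroboration of the vinyl group (much faster than ketone reduction by 9-BBN) and B-alkyl Suzuki–Miyaura coupling with the α-bromoacrylate join C8 to C7 without touching a stereocentre.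

Step 7
Reactants: 13 methyl 4-[(1S,2S)-2-[(benzyloxy)methyl]-1-methyl-5-oxocyclohexyl]-2-methylidenebutanoate
Product: 14 methyl (2S,4aR,5S,8aS)-5-[(benzyloxy)methyl]-4a-methyl-8-oxodecahydronaphthalene-2-carboxylate
Conditions: NaOMe (0.3 equiv), MeOH, rt → 50 °C
Reagents that add atoms: none
Why: Intramolecular Michael addition (6-endo-trig) of the C4-ketone enolate through C5 onto the acrylate closes ring B, and base equilibration of the two new α-carbonyl centres gives the trans-decalin (H-5 anti to CH3-10) with the C7 ester equatorial, cis to CH3-10.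

Step 8
Reactants: 14 methyl (2S,4aR,5S,8aS)-5-[(benzyloxy)methyl]-4a-methyl-8-oxodecahydronaphthalene-2-carboxylate
Product: 15 (1R,4S,4aR,7S,8aS)-4-[(benzyloxy)methyl]-7-(2-hydroxypropan-2-yl)-1,4a-dimethyldecahydronaphthalen-1-ol
Conditions: MeMgBr (6 equiv), CeCl3, THF, −78 °C → rt
Reagents that add atoms: methylmagnesium bromide, C[Mg]Br
Why: Grignard addition in which methyl attacks the C4 ketone from the equatorial side, away from the syn-axial C10 methyl, giving the axial hydroxyl cis to CH3-10, while double addition to the ester builds the C7 hydroxypropyl group.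

Step 9
Reactants: 15 (1R,4S,4aR,7S,8aS)-4-[(benzyloxy)methyl]-7-(2-hydroxypropan-2-yl)-1,4a-dimethyldecahydronaphthalen-1-ol
Product: 16 (1R,4S,4aR,7S,8aS)-4-(hydroxymethyl)-7-(2-hydroxypropan-2-yl)-1,4a-dimethyldecahydronaphthalen-1-ol
Conditions: H2 (1 atm), Pd/C, EtOH, rt
Reagents that add atoms: none
Why: Hydrogenolysis of the benzyl ether frees the primary alcohol while the tertiary alcohols are inert.

Step 10
Reactants: 16 (1R,4S,4aR,7S,8aS)-4-(hydroxymethyl)-7-(2-hydroxypropan-2-yl)-1,4a-dimethyldecahydronaphthalen-1-ol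
Product: 17 (1S,4R,4aS,6S,8aS)-4-hydroxy-6-(2-hydroxypropan-2-yl)-4,8a-dimethyldecahydronaphthalene-1-carbaldehyde
Conditions: TEMPO (10 mol %), PhI(OAc)2, CH2Cl2, rt
Reagents that add atoms: none
Why: TEMPO-catalysed oxidation converts only the primary alcohol into the aldehyde, whose equatorial C1 configuration is also the thermodynamically preferred one.

Step 11
Reactants: 18 benzene-1,3,5-triol (phloroglucinol)
Product: 19 1,3,5-trimethoxybenzene
Conditions: Me2SO4, K2CO3, acetone, reflux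
Reagents that add atoms: dimethyl sulfate, COS(=O)(=O)OC
Why: Threefold Williamson O-methylation of the phenol.

Step 12
Reactants: 19 1,3,5-trimethoxybenzene
Product: 20 2,4,6-trimethoxybenzene-1,3-dicarbaldehyde
Conditions: Cl2CHOMe (3 equiv), TiCl4 (3 equiv), CH2Cl2, −10 °C → rt; then H2O
Reagents that add atoms: dichloromethyl methyl ether, COC(Cl)Cl; water, O
Why: Twofold Rieche formylation (electrophilic aromatic substitution), the ring staying nucleophilic enough after the first formyl group because of its three methoxy groups.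

Step 13
Reactants: 20 2,4,6-trimethoxybenzene-1,3-dicarbaldehyde
Product: 21 5-bromo-2,4,6-trimethoxybenzene-1,3-dicarbaldehyde
Conditions: NBS, MeCN, rt
Reagents that add atoms: N-bromosuccinimide, O=C1CCC(=O)N1Br
Why: Electrophilic aromatic bromination at the only free position, which is ortho/para to all three methoxy groups and meta to both formyl groups.

Step 14
Reactants: 21 5-bromo-2,4,6-trimethoxybenzene-1,3-dicarbaldehyde
Product: 22 2,2′-(5-bromo-2,4,6-trimethoxy-1,3-phenylene)bis(1,3-dithiane)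
Conditions: HS(CH2)3SH, BF3·OEt2 (cat.), CH2Cl2, rt
Reagents that add atoms: propane-1,3-dithiol, SCCCS
Why: Dithioacetalisation masks both aldehydes as 1,3-dithianes that tolerate aryllithium formation and the later Lewis acid step.

Step 15
Reactants: 23 3-chloro-2-methylprop-1-ene
Product: 25 trimethyl(2-methylprop-2-en-1-yl)silane, via methallylmagnesium chloride 24 (not isolated)
Conditions: Mg, TMSCl, THF, 0 °C → reflux
Reagents that add atoms: chlorotrimethylsilane, C[Si](C)(C)Cl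
Why: Barbier-type Grignard formation and in situ silylation give the allylsilane.

Step 16
Reactants: 22 2,2′-(5-bromo-2,4,6-trimethoxy-1,3-phenylene)bis(1,3-dithiane); 17 (1S,4R,4aS,6S,8aS)-4-hydroxy-6-(2-hydroxypropan-2-yl)-4,8a-dimethyldecahydronaphthalene-1-carbaldehyde
Product: 27 [3,5-bis(1,3-dithian-2-yl)-2,4,6-trimethoxyphenyl][(1S,4R,4aS,6S,8aR)-4-hydroxy-6-(2-hydroxypropan-2-yl)-4,8a-dimethyldecahydronaphthalen-1-yl]methanol (both C9′ epimers), via aryllithium 26 (not isolated)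
Conditions: 22 (3.3 equiv), n-BuLi (3.3 equiv), THF, −78 °C; then 17, −78 → −30 °C
Reagents that add atoms: none
Why: Bromine–lithium exchange (far faster than dithiane deprotonation at −78 °C) and 1,2-addition of the aryllithium to the aldehyde forge the C9′–aryl bond, two equivalents being consumed by the tertiary hydroxyl groups; the carbinol configuration is irrelevant because it is ionised in the next step.

Step 17
Reactants: 27 the aryl carbinol (both C9′ epimers); 25 trimethyl(2-methylprop-2-en-1-yl)silane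
Product: 28 2,2′-{5-[(1R)-1-[(1R,4R,4aS,6S,8aR)-4-hydroxy-6-(2-hydroxypropan-2-yl)-4,8a-dimethyldecahydronaphthalen-1-yl]-3-methylbut-3-en-1-yl]-2,4,6-trimethoxy-1,3-phenylene}bis(1,3-dithiane)
Conditions: Bi(OTf)3 (10 mol %), CH2Cl2/MeNO2, −40 → 0 °C
Reagents that add atoms: none
Why: SN1 Hosomi–Sakurai-type allylation in which the trimethoxyaryl-stabilised benzylic cation is locked by A(1,3) strain with H-1 in the aryl plane, so the allylsilane attacks from the C2 side, anti to quaternary C10, which gives (9′R).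

Step 18
Reactants: 28 the methallyl compound
Product: 29 2,2′-{5-[(1R)-1-[(1R,4R,4aS,6S,8aR)-4-hydroxy-6-(2-hydroxypropan-2-yl)-4,8a-dimethyldecahydronaphthalen-1-yl]-3-methylbutyl]-2,4,6-trimethoxy-1,3-phenylene}bis(1,3-dithiane)
Conditions: TsNHNH2, NaOAc, DME/H2O, reflux
Reagents that add atoms: none
Why: Diimide reduction saturates the 1,1-disubstituted alkene by concerted hydrogen transfer and, unlike palladium-catalysed hydrogenation, is not poisoned by the thioacetals.

Step 19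
Reactants: 29 the isobutyl bis(dithiane)
Product: 30 5-[(1R)-1-[(1R,4R,4aS,6S,8aR)-4-hydroxy-6-(2-hydroxypropan-2-yl)-4,8a-dimethyldecahydronaphthalen-1-yl]-3-methylbutyl]-2,4,6-trimethoxybenzene-1,3-dicarbaldehyde
Conditions: MeI, CaCO3, MeCN/H2O, 45 °C
Reagents that add atoms: water, O
Why: S-Methylation turns each dithiane into a leaving group and hydrolysis unmasks both formyl groups under near-neutral conditions that spare the tertiary alcohols.

Step 20
Reactants: 30 the dialdehyde trimethyl ether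
Product: 31 5-[(1R)-1-[(1R,4R,4aS,6S,8aR)-4-hydroxy-6-(2-hydroxypropan-2-yl)-4,8a-dimethyldecahydronaphthalen-1-yl]-3-methylbutyl]-2,4,6-trihydroxybenzene-1,3-dicarbaldehyde (CNP0409870.6)
Conditions: NaSEt, DMF, 110 °C; then 1 M HCl
Reagents that add atoms: none
Why: SN2 O-demethylation by thiolate, each methoxy group being activated by an ortho formyl group, liberates the phloroglucinol under basic conditions that leave both tertiary alcohols intact.

## Compound list

1 | methyl acrylate | C=CC(=O)OC | starting material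
2 | methyl 2,3-dibromopropanoate (racemic) | COC(=O)C(Br)CBr | intermediate
3 | methyl 2-bromoprop-2-enoate | COC(=O)C(Br)=C | intermediate
4 | 3-(benzyloxy)propanal | O=CCCOCc1ccccc1 | starting material
5 | but-3-en-2-one (methyl vinyl ketone) | CC(=O)C=C | starting material
6 | (R)-2-[(benzyloxy)methyl]-5-oxohexanal | c1ccccc1COC[C@H](C=O)CCC(C)=O | intermediate
7 | (S)-4-[(benzyloxy)methyl]cyclohex-2-en-1-one | c1ccccc1COC[C@H]1CCC(=O)C=C1 | intermediate
8 | lithium (3R,4S)-4-[(benzyloxy)methyl]-3-methylcyclohex-1-en-1-olate | c1ccccc1COC[C@H]1CCC([O-])=C[C@@H]1C.[Li+] | intermediate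
9 | (S)-4-[(benzyloxy)methyl]-3-methylcyclohex-2-en-1-one | c1ccccc1COC[C@H]1CCC(=O)C=C1C | intermediate
10 | trimethyl{[(3R,4S)-4-[(benzyloxy)methyl]-3-ethenyl-3-methylcyclohex-1-en-1-yl]oxy}silane | c1ccccc1COC[C@H]1CCC(O[Si](C)(C)C)=C[C@]1(C)C=C | intermediate
11 | (3R,4S)-4-[(benzyloxy)methyl]-3-ethenyl-3-methylcyclohexan-1-one | c1ccccc1COC[C@H]1CCC(=O)C[C@]1(C)C=C | intermediate
12 | (3S,4S)-4-[(benzyloxy)methyl]-3-[2-(9-borabicyclo[3.3.1]nonan-9-yl)ethyl]-3-methylcyclohexan-1-one | c1ccccc1COC[C@H]1CCC(=O)C[C@]1(C)CCB1C2CCCC1CCC2 | intermediate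
13 | methyl 4-[(1S,2S)-2-[(benzyloxy)methyl]-1-methyl-5-oxocyclohexyl]-2-methylidenebutanoate | c1ccccc1COC[C@H]1CCC(=O)C[C@]1(C)CCC(=C)C(=O)OC | intermediate
14 | methyl (2S,4aR,5S,8aS)-5-[(benzyloxy)methyl]-4a-methyl-8-oxodecahydronaphthalene-2-carboxylate | c1ccccc1COC[C@H]1CCC(=O)[C@H]2C[C@@H](C(=O)OC)CC[C@]12C | intermediate
15 | (1R,4S,4aR,7S,8aS)-4-[(benzyloxy)methyl]-7-(2-hydroxypropan-2-yl)-1,4a-dimethyldecahydronaphthalen-1-ol | c1ccccc1COC[C@H]1CC[C@@](C)(O)[C@H]2C[C@@H](C(C)(C)O)CC[C@]12C | intermediate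
16 | (1R,4S,4aR,7S,8aS)-4-(hydroxymethyl)-7-(2-hydroxypropan-2-yl)-1,4a-dimethyldecahydronaphthalen-1-ol | OC[C@H]1CC[C@@](C)(O)[C@H]2C[C@@H](C(C)(C)O)CC[C@]12C | intermediate
17 | (1S,4R,4aS,6S,8aS)-4-hydroxy-6-(2-hydroxypropan-2-yl)-4,8a-dimethyldecahydronaphthalene-1-carbaldehyde | O=C[C@H]1CC[C@@](C)(O)[C@H]2C[C@@H](C(C)(C)O)CC[C@]12C | intermediate
18 | benzene-1,3,5-triol (phloroglucinol) | Oc1cc(O)cc(O)c1 | starting material
19 | 1,3,5-trimethoxybenzene | COc1cc(OC)cc(OC)c1 | intermediate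
20 | 2,4,6-trimethoxybenzene-1,3-dicarbaldehyde | COc1cc(OC)c(C=O)c(OC)c1C=O | intermediate
21 | 5-bromo-2,4,6-trimethoxybenzene-1,3-dicarbaldehyde | COc1c(Br)c(OC)c(C=O)c(OC)c1C=O | intermediate
22 | 2,2′-(5-bromo-2,4,6-trimethoxy-1,3-phenylene)bis(1,3-dithiane) | COc1c(Br)c(OC)c(C2SCCCS2)c(OC)c1C1SCCCS1 | intermediate
23 | 3-chloro-2-methylprop-1-ene | CC(=C)CCl | starting material
24 | (2-methylprop-2-en-1-yl)magnesium chloride | CC(=C)C[Mg]Cl | intermediate
25 | trimethyl(2-methylprop-2-en-1-yl)silane | CC(=C)C[Si](C)(C)C | intermediate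
26 | [3,5-bis(1,3-dithian-2-yl)-2,4,6-trimethoxyphenyl]lithium | COc1c([Li])c(OC)c(C2SCCCS2)c(OC)c1C1SCCCS1 | intermediate
27 | [3,5-bis(1,3-dithian-2-yl)-2,4,6-trimethoxyphenyl][(1S,4R,4aS,6S,8aR)-4-hydroxy-6-(2-hydroxypropan-2-yl)-4,8a-dimethyldecahydronaphthalen-1-yl]methanol (both C9′ epimers) | OC(c1c(OC)c(C2SCCCS2)c(OC)c(C3SCCCS3)c1OC)[C@H]1CC[C@@](C)(O)[C@H]2C[C@@H](C(C)(C)O)CC[C@]12C | intermediate
28 | 2,2′-{5-[(1R)-1-[(1R,4R,4aS,6S,8aR)-4-hydroxy-6-(2-hydroxypropan-2-yl)-4,8a-dimethyldecahydronaphthalen-1-yl]-3-methylbut-3-en-1-yl]-2,4,6-trimethoxy-1,3-phenylene}bis(1,3-dithiane) | C=C(C)C[C@@H](c1c(OC)c(C2SCCCS2)c(OC)c(C3SCCCS3)c1OC)[C@H]1CC[C@@](C)(O)[C@H]2C[C@@H](C(C)(C)O)CC[C@]12C | intermediate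
29 | 2,2′-{5-[(1R)-1-[(1R,4R,4aS,6S,8aR)-4-hydroxy-6-(2-hydroxypropan-2-yl)-4,8a-dimethyldecahydronaphthalen-1-yl]-3-methylbutyl]-2,4,6-trimethoxy-1,3-phenylene}bis(1,3-dithiane) | CC(C)C[C@@H](c1c(OC)c(C2SCCCS2)c(OC)c(C3SCCCS3)c1OC)[C@H]1CC[C@@](C)(O)[C@H]2C[C@@H](C(C)(C)O)CC[C@]12C | intermediate
30 | 5-[(1R)-1-[(1R,4R,4aS,6S,8aR)-4-hydroxy-6-(2-hydroxypropan-2-yl)-4,8a-dimethyldecahydronaphthalen-1-yl]-3-methylbutyl]-2,4,6-trimethoxybenzene-1,3-dicarbaldehyde | CC(C)C[C@@H](c1c(OC)c(C=O)c(OC)c(C=O)c1OC)[C@H]1CC[C@@](C)(O)[C@H]2C[C@@H](C(C)(C)O)CC[C@]12C | intermediate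
31 | 5-[(1R)-1-[(1R,4R,4aS,6S,8aR)-4-hydroxy-6-(2-hydroxypropan-2-yl)-4,8a-dimethyldecahydronaphthalen-1-yl]-3-methylbutyl]-2,4,6-trihydroxybenzene-1,3-dicarbaldehyde | CC(C)C[C@@H](c1c(O)c(C=O)c(O)c(C=O)c1O)[C@H]1CC[C@@](C)(O)[C@H]2C[C@@H](C(C)(C)O)CC[C@]12C | target

## Step count and risks

Total step count: 20.
Longest linear sequence: 13 steps (steps 3–10, then 16–20).

The three steps most likely to fail:

**Step 6 (B-alkyl Suzuki coupling next to a free ketone, with a polymerisable bromoacrylate).** The fallback sets out from 11 and returns at 13. Hydroborate the vinyl group of 11 with 9-BBN and oxidise (NaBO3) to the primary alcohol (3S,4S)-4-[(benzyloxy)methyl]-3-(2-hydroxyethyl)-3-methylcyclohexan-1-one F1. Convert it with I2, PPh3 and imidazole into the iodide (3R,4S)-4-[(benzyloxy)methyl]-3-(2-iodoethyl)-3-methylcyclohexan-1-one F2. Insert zinc (Zn dust, LiCl, THF) to give the ketone-tolerant alkylzinc iodide F3 and couple it with 3 in a Negishi reaction (Pd(PPh3)4) to reach 13.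

**Step 16 (hindered aryllithium carrying two dithianes, added to a diol aldehyde).** The fallback sets out from 17 (and uses 19) and returns at 30. Lithiate the cheap arene 19 directly (n-BuLi, THF, 0 °C) to (2,4,6-trimethoxyphenyl)lithium F4 and add it in excess to 17 to give the carbinol (2,4,6-trimethoxyphenyl)[(1S,4R,4aS,6S,8aR)-4-hydroxy-6-(2-hydroxypropan-2-yl)-4,8a-dimethyldecahydronaphthalen-1-yl]methanol F5. Allylate with 25 as in step 17 to the methallyl compound (1R,4R,4aR,7S,8aS)-7-(2-hydroxypropan-2-yl)-1,4a-dimethyl-4-[(1R)-3-methyl-1-(2,4,6-trimethoxyphenyl)but-3-en-1-yl]decahydronaphthalen-1-ol F6. Hydrogenate (H2, Pd/C) to the isobutyl compound (1R,4R,4aR,7S,8aS)-7-(2-hydroxypropan-2-yl)-1,4a-dimethyl-4-[(1R)-3-methyl-1-(2,4,6-trimethoxyphenyl)butyl]decahydronaphthalen-1-ol F7. Introduce the formyl groups last by two ortho-lithiation/DMF cycles (n-BuLi, TMEDA; DMF), passing through the mono-aldehyde 3-[(1R)-1-[(1R,4R,4aS,6S,8aR)-4-hydroxy-6-(2-hydroxypropan-2-yl)-4,8a-dimethyldecahydronaphthalen-1-yl]-3-methylbutyl]-2,4,6-trimethoxybenzaldehyde F8, to arrive at 30.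

**Step 17 (facial selectivity of the SN1 allylation at C9′).** The fallback sets out from 27 and returns at 28. Oxidise 27 (MnO2) to the aryl ketone [3,5-bis(1,3-dithian-2-yl)-2,4,6-trimethoxyphenyl][(1S,4R,4aS,6S,8aS)-4-hydroxy-6-(2-hydroxypropan-2-yl)-4,8a-dimethyldecahydronaphthalen-1-yl]methanone F9. Add the Grignard reagent 24 to obtain the tertiary carbinol 1-[3,5-bis(1,3-dithian-2-yl)-2,4,6-trimethoxyphenyl]-1-[(1S,4R,4aS,6S,8aS)-4-hydroxy-6-(2-hydroxypropan-2-yl)-4,8a-dimethyldecahydronaphthalen-1-yl]-3-methylbut-3-en-1-ol F10. Remove its hydroxyl by ionic hydrogenation (Et3SiH, BF3·OEt2, CH2Cl2, −78 °C). Hydride now enters the open face of the same A(1,3)-locked cation, so this order gives the C9′ epimer of whatever the direct allylation gives. It is therefore the remedy only if step 17 favours the wrong face; in that case it leads to 28. If step 17 is merely unselective, the C9′ epimers of 28 have to be separated.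

Further compounds
F1 | step 6 | (3S,4S)-4-[(benzyloxy)methyl]-3-(2-hydroxyethyl)-3-methylcyclohexan-1-one | c1ccccc1COC[C@H]1CCC(=O)C[C@]1(C)CCO
F2 | step 6 | (3R,4S)-4-[(benzyloxy)methyl]-3-(2-iodoethyl)-3-methylcyclohexan-1-one | c1ccccc1COC[C@H]1CCC(=O)C[C@]1(C)CCI
F3 | step 6 | {2-[(1R,2S)-2-[(benzyloxy)methyl]-1-methyl-5-oxocyclohexyl]ethyl}zinc iodide | c1ccccc1COC[C@H]1CCC(=O)C[C@]1(C)CC[Zn]I
F4 | step 16 | (2,4,6-trimethoxyphenyl)lithium | COc1cc(OC)c([Li])c(OC)c1
F5 | step 16 | (2,4,6-trimethoxyphenyl)[(1S,4R,4aS,6S,8aR)-4-hydroxy-6-(2-hydroxypropan-2-yl)-4,8a-dimethyldecahydronaphthalen-1-yl]methanol (both C9′ epimers) | OC(c1c(OC)cc(OC)cc1OC)[C@H]1CC[C@@](C)(O)[C@H]2C[C@@H](C(C)(C)O)CC[C@]12C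
F6 | step 16 | (1R,4R,4aR,7S,8aS)-7-(2-hydroxypropan-2-yl)-1,4a-dimethyl-4-[(1R)-3-methyl-1-(2,4,6-trimethoxyphenyl)but-3-en-1-yl]decahydronaphthalen-1-ol | C=C(C)C[C@@H](c1c(OC)cc(OC)cc1OC)[C@H]1CC[C@@](C)(O)[C@H]2C[C@@H](C(C)(C)O)CC[C@]12C
F7 | step 16 | (1R,4R,4aR,7S,8aS)-7-(2-hydroxypropan-2-yl)-1,4a-dimethyl-4-[(1R)-3-methyl-1-(2,4,6-trimethoxyphenyl)butyl]decahydronaphthalen-1-ol | CC(C)C[C@@H](c1c(OC)cc(OC)cc1OC)[C@H]1CC[C@@](C)(O)[C@H]2C[C@@H](C(C)(C)O)CC[C@]12C
F8 | step 16 | 3-[(1R)-1-[(1R,4R,4aS,6S,8aR)-4-hydroxy-6-(2-hydroxypropan-2-yl)-4,8a-dimethyldecahydronaphthalen-1-yl]-3-methylbutyl]-2,4,6-trimethoxybenzaldehyde | CC(C)C[C@@H](c1c(OC)cc(OC)c(C=O)c1OC)[C@H]1CC[C@@](C)(O)[C@H]2C[C@@H](C(C)(C)O)CC[C@]12C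
F9 | step 17 | [3,5-bis(1,3-dithian-2-yl)-2,4,6-trimethoxyphenyl][(1S,4R,4aS,6S,8aS)-4-hydroxy-6-(2-hydroxypropan-2-yl)-4,8a-dimethyldecahydronaphthalen-1-yl]methanone | O=C(c1c(OC)c(C2SCCCS2)c(OC)c(C3SCCCS3)c1OC)[C@H]1CC[C@@](C)(O)[C@H]2C[C@@H](C(C)(C)O)CC[C@]12C
F10 | step 17 | 1-[3,5-bis(1,3-dithian-2-yl)-2,4,6-trimethoxyphenyl]-1-[(1S,4R,4aS,6S,8aS)-4-hydroxy-6-(2-hydroxypropan-2-yl)-4,8a-dimethyldecahydronaphthalen-1-yl]-3-methylbut-3-en-1-ol (both C9′ epimers) | C=C(C)CC(O)(c1c(OC)c(C2SCCCS2)c(OC)c(C3SCCCS3)c1OC)[C@H]1CC[C@@](C)(O)[C@H]2C[C@@H](C(C)(C)O)CC[C@]12C
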